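Everything rests on cutting the O1–C2 bond of upper ring C. Upper C2 is benzylic to ring B, and the ring B hydroxyl sits para to it. A C2 carbinol therefore loses water under a chiral phosphoric acid and becomes a para-quinone methide. The C8a hydroxyl of ring A adds to the methide carbon. This one operation forms O1–C2, closes ring C and sets C2 trans to the C4 aryl group. The precursor is an open 1,3,3-triarylpropan-1-ol with free phenols only on ring B and at C8a. C4 is already fixed by rhodium-catalysed conjugate arylation. The all-cis lower flavan-3,4-diol hangs on C6' with every oxygen benzylated, so one neutral hydrogenolysis finishes.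

Key step: step 17

Remarks before the steps
- Numbering: flavan numbering is used. Plain locants and rings A, B, C belong to the upper 3-deoxy unit. Primed locants and rings A', B', C' belong to the lower 3,4-diol unit.
- Abbreviation: Lw = the (2R,3R,4R)-3,4,7,8-tetrakis(benzyloxy)-2-[4-(benzyloxy)phenyl]chroman-6-yl group.
- Configuration read from the target: upper unit (2S,4S), 2,4-trans; lower unit (2'R,3'R,4'R), 2',3'-cis-3',4'-cis.
- CIP letter at C4: while O7' is benzylated, C6' outranks C4a at C4. The unchanged geometry is therefore written R in 25–29 and S only in 30.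
- Lower diol: a syn-dihydroxylation of flavene 10 would arrive anti to ring B' and give the 2',3'-trans diol. The two oxygens are therefore placed on the ring B' face by way of a bromohydrin and carbon dioxide.
- Diol protection: a ketal on the lower diol would need acid after ring C is closed, and acid is what reopens O1–C2. Both alcohols are therefore carried as benzyl ethers.
- Phenol masks: the two phenols that must be free in step 17 are masked as allyl ethers. These survive hydroxide and leave without acid.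
- Assumption: the sense of induction of (S,S)-Ph-bod* (step 4) and (R,R)-Ph-bod* (step 15) is taken from their behaviour with simple enones, and that of (R)-TRIP (step 17) is provisional. Each is available as its antipode should a first run show the opposite sense.

Step 1
Reactants: 1 2',3',4'-trihydroxyacetophenone (gallacetophenone)
Product: 2 1-[3,4-bis(benzyloxy)-2-hydroxyphenyl]ethanone
Conditions: BnBr (2.1 equiv), K2CO3 (2.2 equiv), DMF, 25 °C
Reagents that add atoms: benzyl bromide, BrCc1ccccc1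
Why: Williamson etherification that exploits the hydrogen bond between the 2-hydroxyl and the acetyl group, which makes this hydroxyl the least reactive so that only O3 and O4 are benzylated.

Step 2
Reactants: 2 1-[3,4-bis(benzyloxy)-2-hydroxyphenyl]ethanone
Product: 3 1-[3,4-bis(benzyloxy)-5-bromo-2-hydroxyphenyl]ethanone
Conditions: NBS (1.0 equiv), MeCN, 0 °C, dark
Reagents that add atoms: N-bromosuccinimide, O=C1CCC(=O)N1Br
Why: Electrophilic aromatic bromination goes para to the free phenol and ortho to the 4-benzyloxy group, the only other open position being meta to the phenol and next to the acyl group, and the bromine marks the carbon that becomes C6'.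

Step 3
Reactants: 3 1-[3,4-bis(benzyloxy)-5-bromo-2-hydroxyphenyl]ethanone
Product: 5 7,8-bis(benzyloxy)-6-bromo-4H-chromen-4-one, via enaminone 4 (not isolated)
Conditions: Me2NCH(OMe)2 (3 equiv), toluene, 100 °C; then conc. HCl, CH2Cl2, 25 °C
Reagents that add atoms: N,N-dimethylformamide dimethyl acetal, COC(OC)N(C)C
Why: Enaminone route to chromones, in which the acetal condenses with the methyl ketone and acid lets the phenol add to the enaminone carbon and expel dimethylamine, which supplies C2' and closes ring C' as a flat enone.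

Step 4
Reactants: 5 7,8-bis(benzyloxy)-6-bromo-4H-chromen-4-one; 6 4-(benzyloxy)phenylboronic acid
Product: 7 (2S)-7,8-bis(benzyloxy)-2-[4-(benzyloxy)phenyl]-6-bromochroman-4-one
Conditions: 6 (2 equiv), [RhCl(C2H4)2]2 (2.5 mol %), (S,S)-Ph-bod* (5.5 mol %), K3PO4 (0.5 equiv), toluene/H2O 10:1, 40 °C
Reagents that add atoms: none
Why: Hayashi–Miyaura asymmetric 1,4-addition to a chromone, in which the aryl–rhodium species held by the C2-symmetric diene inserts C2'=C3' from the Re face of C2' and so sets C2' (S here, R once C3' carries a heteroatom), while the aryl bromide and benzyl ethers are inert to monovalent rhodium.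

Step 5
Reactants: 7 (2S)-7,8-bis(benzyloxy)-2-[4-(benzyloxy)phenyl]-6-bromochroman-4-one
Product: 8 (2S,4S)-7,8-bis(benzyloxy)-2-[4-(benzyloxy)phenyl]-6-bromochroman-4-ol (2,4-cis)
Conditions: NaBH4 (1.5 equiv), THF/MeOH 4:1, 0 °C
Reagents that add atoms: none
Why: Borohydride reduction in which hydride reaches the carbonyl from the face opposite ring B' to give the 2',4'-cis alcohol, a centre that step 6 removes again, and prompt reduction also ends any risk of base-induced racemisation of the flavanone.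

Step 6
Reactants: 8 (2S,4S)-7,8-bis(benzyloxy)-2-[4-(benzyloxy)phenyl]-6-bromochroman-4-ol
Product: 10 (2S)-7,8-bis(benzyloxy)-2-[4-(benzyloxy)phenyl]-6-bromo-2H-chromene, via mesylate 9 (not isolated)
Conditions: MsCl (1.5 equiv), Et3N (4 equiv), CH2Cl2, 0 to 40 °C
Reagents that add atoms: none
Why: Mesylation followed by E1 elimination, since the C4' mesylate is benzylic with O7' para and O1' ortho, ionises at once and loses H3' to triethylamine, and the basic medium leaves the C2' ether centre untouched.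

Step 7
Reactants: 10 (2S)-7,8-bis(benzyloxy)-2-[4-(benzyloxy)phenyl]-6-bromo-2H-chromene
Product: 11 (2R,3S,4R)-7,8-bis(benzyloxy)-2-[4-(benzyloxy)phenyl]-3,6-dibromochroman-4-ol (2,3-trans-3,4-trans)
Conditions: NBS (1.05 equiv), THF/H2O 4:1, 0 °C, dark
Reagents that add atoms: N-bromosuccinimide, O=C1CCC(=O)N1Br; water, O
Why: Bromohydrin formation by electrophilic anti addition, in which bromine is delivered to C3' on the face away from ring B' and water captures benzylic C4' anti to bromine, so that O4' ends on the ring B' face.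

Step 8
Reactants: 11 (2R,3S,4R)-7,8-bis(benzyloxy)-2-[4-(benzyloxy)phenyl]-3,6-dibromochroman-4-ol
Product: 14 (2R,3R,4R)-7,8-bis(benzyloxy)-2-[4-(benzyloxy)phenyl]-6-bromochroman-3,4-diol (all-cis), via epoxide 12 (not isolated), via cyclic carbonate 13 (not isolated)
Conditions: Cs2CO3 (2 equiv), n-Bu4NBr (0.2 equiv), CO2 (1 atm), DMF, 60 °C; then 2 M NaOH, THF/MeOH, 25 °C
Reagents that add atoms: carbon dioxide, O=C=O
Why: Halohydrin-to-cyclic-carbonate conversion followed by saponification, in which the C4' alkoxide displaces the C3' bromide from the ring B' face (inversion at C3'), bromide reopens the oxirane at benzylic C4', the C3' alkoxide takes up CO2 and recloses at C4' (double inversion there), so that only the cis-fused carbonate on the ring B' face can form and hydrolysis at its carbonyl carbon leaves the all-cis diol.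

Step 9
Reactants: 14 (2R,3R,4R)-7,8-bis(benzyloxy)-2-[4-(benzyloxy)phenyl]-6-bromochroman-3,4-diol
Product: 15 (2R,3R,4R)-3,4,7,8-tetrakis(benzyloxy)-2-[4-(benzyloxy)phenyl]-6-bromochroman (Lw–Br)
Conditions: NaH (3 equiv), BnBr (3 equiv), n-Bu4NI (0.1 equiv), DMF, 0 to 25 °C
Reagents that add atoms: benzyl bromide, BrCc1ccccc1
Why: Williamson etherification of both secondary alkoxides, chosen so that the lower diol is unmasked later by the same neutral hydrogenolysis as the phenols and never needs acid.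

Step 10
Reactants: 15 Lw–Br
Product: 18 Lw–B(OH)2 (the chroman-6-ylboronic acid), via aryllithium 16 (not isolated), via lithium borate 17 (not isolated)
Conditions: B(OiPr)3 (1.5 equiv), n-BuLi (1.2 equiv), THF/toluene, −78 °C; then 1 M HCl, 0 °C
Reagents that add atoms: triisopropyl borate, CC(C)OB(OC(C)C)OC(C)C; water, O
Why: Bromine–lithium exchange with in situ borate quench, where exchange at −78 °C outruns benzylic deprotonation, the aryllithium is trapped at once by the borate already present, and dilute acid hydrolyses the ate complex to the boronic acid.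

Step 11
Reactants: 19 2,3,4-trihydroxybenzaldehyde
Product: 20 3,4-bis(benzyloxy)-2-hydroxybenzaldehyde
Conditions: BnBr (2.05 equiv), K2CO3 (2.1 equiv), DMF, 25 °C
Reagents that add atoms: benzyl bromide, BrCc1ccccc1
Why: Williamson etherification with the same hydrogen-bond logic as step 1, the 2-hydroxyl chelated to the formyl group staying free.

Step 12
Reactants: 20 3,4-bis(benzyloxy)-2-hydroxybenzaldehyde
Product: 21 2-(allyloxy)-3,4-bis(benzyloxy)benzaldehyde
Conditions: allyl bromide (1.5 equiv), K2CO3 (2 equiv), DMF, 60 °C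
Reagents that add atoms: allyl bromide, C=CCBr
Why: Williamson allylation of the remaining chelated phenol under slightly more forcing conditions puts on the future O1 a group that zerovalent palladium removes later without acid and without touching benzyl ethers.

Step 13
Reactants: 22 4'-hydroxyacetophenone
Product: 23 4'-(allyloxy)acetophenone
Conditions: allyl bromide (1.2 equiv), K2CO3 (1.5 equiv), acetone, reflux
Reagents that add atoms: allyl bromide, C=CCBr
Why: Williamson allylation gives ring B the same base-stable, palladium-labile mask, which, unlike a silyl ether, survives the hydroxide of step 14.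

Step 14
Reactants: 21 2-(allyloxy)-3,4-bis(benzyloxy)benzaldehyde; 23 4'-(allyloxy)acetophenone
Product: 24 (E)-3-[2-(allyloxy)-3,4-bis(benzyloxy)phenyl]-1-[4-(allyloxy)phenyl]prop-2-en-1-one
Conditions: KOH (aq), EtOH, 25 °C
Reagents that add atoms: none
Why: Claisen–Schmidt condensation (crossed aldol, then E1cB dehydration) between a non-enolisable aldehyde and a methyl ketone gives the (E)-enone under thermodynamic control.

Step 15
Reactants: 18 Lw–B(OH)2; 24 (E)-3-[2-(allyloxy)-3,4-bis(benzyloxy)phenyl]-1-[4-(allyloxy)phenyl]prop-2-en-1-one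
Product: 25 (3R)-3-[2-(allyloxy)-3,4-bis(benzyloxy)phenyl]-1-[4-(allyloxy)phenyl]-3-Lw-propan-1-one
Conditions: 24 (1.5 equiv), [RhCl(C2H4)2]2 (2.5 mol %), (R,R)-Ph-bod* (5.5 mol %), KOH (0.5 equiv, 1.5 M aq), 1,4-dioxane, 35 °C
Reagents that add atoms: none
Why: Hayashi–Miyaura asymmetric 1,4-addition to a chalcone, in which transmetallation gives the C6'–rhodium aryl, the diene pocket steers its migration to the Re face of the enone β-carbon and so sets C4 under catalyst control (the lower-unit centres being remote), and the cheap enone is used in excess because the boronic acid is the precious partner.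

Step 16
Reactants: 25 (3R)-3-[2-(allyloxy)-3,4-bis(benzyloxy)phenyl]-1-[4-(allyloxy)phenyl]-3-Lw-propan-1-one
Product: 27 (3R)-3-[3,4-bis(benzyloxy)-2-hydroxyphenyl]-1-(4-hydroxyphenyl)-3-Lw-propan-1-ol (both C1 epimers), via bis-allyl carbinol 26 (not isolated)
Conditions: NaBH4 (2 equiv), THF/MeOH 4:1, 0 °C; then Pd(PPh3)4 (5 mol %), NaBH4 (4 equiv), THF, 25 °C; pH 7 buffer work-up, Et3N-washed silica
Reagents that add atoms: none
Why: Borohydride reduction of the ketone followed in the same flask by palladium-catalysed reductive deallylation (Tsuji–Trost-type ionisation of the aryl allyl ethers and hydride capture to propene), the carbinol needing no stereocontrol because step 17 erases it and the non-acidic medium keeping the labile 4-hydroxybenzylic alcohol and all benzyl ethers intact.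

Step 17
Reactants: 27 (3R)-3-[3,4-bis(benzyloxy)-2-hydroxyphenyl]-1-(4-hydroxyphenyl)-3-Lw-propan-1-ol (both C1 epimers)
Product: 29 (2S,4R)-7,8-bis(benzyloxy)-2-(4-hydroxyphenyl)-4-Lw-chroman (2,4-trans), via para-quinone methide 28 (not isolated)
Conditions: (R)-TRIP [3,3'-bis(2,4,6-triisopropylphenyl)-1,1'-binaphthyl-2,2'-diyl hydrogen phosphate] (10 mol %), 4 Å molecular sieves, toluene (0.02 M), −20 °C; Et3N quench at −20 °C
Reagents that add atoms: none
Why: The phosphoric acid protonates the benzylic hydroxyl of 27, water leaves with push from the para phenol of ring B, and both carbinol epimers converge on the planar para-quinone methide 28, which stays hydrogen-bonded to the phosphate. The C8a hydroxyl of ring A then adds to the exocyclic methide carbon in an oxa-1,6-conjugate addition that rearomatises ring B, the closest known reaction type being the chiral-phosphoric-acid-catalysed intramolecular oxa-1,6-addition to para-quinone methides made in situ from 4-hydroxybenzyl alcohols. Ring C closes in the 6-exo-trig mode, because the attacked double bond between C2 and the ipso carbon of ring B lies outside the new ring. C2 is the only new stereocentre and is set by the catalyst, whose bifunctional pocket binds the methide carbonyl and the phenol and must guide oxygen to the Si face of C2 (2S, trans to the C4 aryl group), while the substrate bias toward the cis ring should be small because the C4 aryl group can sit pseudo-axial to avoid H5. Chemoselectivity rests on 27 itself: only ring B has a free para hydroxyl, so C2' and C4' with their benzyl ethers cannot give a neutral methide, and the C8a hydroxyl is the only nucleophile within reach. Because closure is reversible in acid, low temperature, sieves, dilution and the cold amine quench keep the outcome kinetic.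

Step 18
Reactants: 29 (2S,4R)-7,8-bis(benzyloxy)-2-(4-hydroxyphenyl)-4-Lw-chroman
Product: 30 CNP0209379.1, (2R,3R,4R)-6-[(2S,4S)-7,8-dihydroxy-2-(4-hydroxyphenyl)chroman-4-yl]-2-(4-hydroxyphenyl)chroman-3,4,7,8-tetrol
Conditions: H2 (1 atm), 20 % Pd(OH)2/C, THF/MeOH 1:1, 25 °C; filtration and concentration under argon
Reagents that add atoms: none
Why: Catalytic hydrogenolysis of the seven O-benzyl groups, whose unhindered PhCH2–O bonds should be cleaved far faster than the ring C–O bonds at C2, C2' and C4' that sit on crowded, poorly adsorbing arenes, while the neutral medium avoids ionisation at C4' and reopening of O1–C2, so no stereocentre is touched.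

Compound list
1 | 2',3',4'-trihydroxyacetophenone (gallacetophenone) | CC(=O)c1ccc(O)c(O)c1O | starting material
2 | 1-[3,4-bis(benzyloxy)-2-hydroxyphenyl]ethanone | CC(=O)c1ccc(OCc2ccccc2)c(OCc2ccccc2)c1O | intermediate
3 | 1-[3,4-bis(benzyloxy)-5-bromo-2-hydroxyphenyl]ethanone | CC(=O)c1cc(Br)c(OCc2ccccc2)c(OCc2ccccc2)c1O | intermediate
4 | (E)-1-[3,4-bis(benzyloxy)-5-bromo-2-hydroxyphenyl]-3-(dimethylamino)prop-2-en-1-one | CN(C)/C=C/C(=O)c1cc(Br)c(OCc2ccccc2)c(OCc2ccccc2)c1O | intermediate
5 | 7,8-bis(benzyloxy)-6-bromo-4H-chromen-4-one | O=c1ccoc2c1cc(Br)c(OCc1ccccc1)c2OCc1ccccc1 | intermediate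
6 | 4-(benzyloxy)phenylboronic acid | OB(O)c1ccc(OCc2ccccc2)cc1 | starting material
7 | (2S)-7,8-bis(benzyloxy)-2-[4-(benzyloxy)phenyl]-6-bromochroman-4-one | Brc1cc2c(c(OCc3ccccc3)c1OCc1ccccc1)O[C@H](c1ccc(OCc3ccccc3)cc1)CC2=O | intermediate
8 | (2S,4S)-7,8-bis(benzyloxy)-2-[4-(benzyloxy)phenyl]-6-bromochroman-4-ol, 2,4-cis | Brc1cc2c(c(OCc3ccccc3)c1OCc1ccccc1)O[C@H](c1ccc(OCc3ccccc3)cc1)C[C@@H]2O | intermediate
9 | 4-O-methanesulfonate of 8 | Brc1cc2c(c(OCc3ccccc3)c1OCc1ccccc1)O[C@H](c1ccc(OCc3ccccc3)cc1)C[C@@H]2OS(C)(=O)=O | intermediate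
10 | (2S)-7,8-bis(benzyloxy)-2-[4-(benzyloxy)phenyl]-6-bromo-2H-chromene | Brc1cc2c(c(OCc3ccccc3)c1OCc1ccccc1)O[C@H](c1ccc(OCc3ccccc3)cc1)C=C2 | intermediate
11 | (2R,3S,4R)-7,8-bis(benzyloxy)-2-[4-(benzyloxy)phenyl]-3,6-dibromochroman-4-ol, 2,3-trans-3,4-trans | Brc1cc2c(c(OCc3ccccc3)c1OCc1ccccc1)O[C@H](c1ccc(OCc3ccccc3)cc1)[C@@H](Br)[C@@H]2O | intermediate
12 | 3,4-epoxide of the 6-bromo-7,8-bis(benzyloxy)-2-[4-(benzyloxy)phenyl]chroman, oxirane oxygen cis to the 2-aryl group, C2 as in 11 | Brc1cc2c(c(OCc3ccccc3)c1OCc1ccccc1)O[C@H](c1ccc(OCc3ccccc3)cc1)[C@@H]1O[C@H]21 | intermediate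
13 | 3,4-cyclic carbonate of 14, cis-fused on the face of the 2-aryl group | Brc1cc2c(c(OCc3ccccc3)c1OCc1ccccc1)O[C@H](c1ccc(OCc3ccccc3)cc1)[C@@H]1OC(=O)O[C@H]21 | intermediate
14 | (2R,3R,4R)-7,8-bis(benzyloxy)-2-[4-(benzyloxy)phenyl]-6-bromochroman-3,4-diol, all-cis | Brc1cc2c(c(OCc3ccccc3)c1OCc1ccccc1)O[C@H](c1ccc(OCc3ccccc3)cc1)[C@H](O)[C@@H]2O | intermediate
15 | (2R,3R,4R)-3,4,7,8-tetrakis(benzyloxy)-2-[4-(benzyloxy)phenyl]-6-bromochroman (Lw–Br) | Brc1cc2c(c(OCc3ccccc3)c1OCc1ccccc1)O[C@H](c1ccc(OCc3ccccc3)cc1)[C@H](OCc1ccccc1)[C@@H]2OCc1ccccc1 | intermediate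
16 | Lw–Li (6-lithio analogue of 15) | [Li]c1cc2c(c(OCc3ccccc3)c1OCc1ccccc1)O[C@H](c1ccc(OCc3ccccc3)cc1)[C@H](OCc1ccccc1)[C@@H]2OCc1ccccc1 | intermediate
17 | lithium Lw-triisopropoxyborate | [Li+].CC(C)O[B-](OC(C)C)(OC(C)C)c1cc2c(c(OCc3ccccc3)c1OCc1ccccc1)O[C@H](c1ccc(OCc3ccccc3)cc1)[C@H](OCc1ccccc1)[C@@H]2OCc1ccccc1 | intermediate
18 | Lw–B(OH)2 | OB(O)c1cc2c(c(OCc3ccccc3)c1OCc1ccccc1)O[C@H](c1ccc(OCc3ccccc3)cc1)[C@H](OCc1ccccc1)[C@@H]2OCc1ccccc1 | intermediate
19 | 2,3,4-trihydroxybenzaldehyde | O=Cc1ccc(O)c(O)c1O | starting material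
20 | 3,4-bis(benzyloxy)-2-hydroxybenzaldehyde | O=Cc1ccc(OCc2ccccc2)c(OCc2ccccc2)c1O | intermediate
21 | 2-(allyloxy)-3,4-bis(benzyloxy)benzaldehyde | O=Cc1ccc(OCc2ccccc2)c(OCc2ccccc2)c1OCC=C | intermediate
22 | 4'-hydroxyacetophenone | CC(=O)c1ccc(O)cc1 | starting material
23 | 4'-(allyloxy)acetophenone | CC(=O)c1ccc(OCC=C)cc1 | intermediate
24 | (E)-3-[2-(allyloxy)-3,4-bis(benzyloxy)phenyl]-1-[4-(allyloxy)phenyl]prop-2-en-1-one | C=CCOc1ccc(C(=O)/C=C/c2ccc(OCc3ccccc3)c(OCc3ccccc3)c2OCC=C)cc1 | intermediate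
25 | (3R)-3-[2-(allyloxy)-3,4-bis(benzyloxy)phenyl]-1-[4-(allyloxy)phenyl]-3-Lw-propan-1-one | C=CCOc1ccc(C(=O)C[C@@H](c2cc3c(c(OCc4ccccc4)c2OCc2ccccc2)O[C@H](c2ccc(OCc4ccccc4)cc2)[C@H](OCc2ccccc2)[C@@H]3OCc2ccccc2)c2ccc(OCc3ccccc3)c(OCc3ccccc3)c2OCC=C)cc1 | intermediate
26 | (3R)-3-[2-(allyloxy)-3,4-bis(benzyloxy)phenyl]-1-[4-(allyloxy)phenyl]-3-Lw-propan-1-ol, both C1 epimers | C=CCOc1ccc(C(O)C[C@@H](c2cc3c(c(OCc4ccccc4)c2OCc2ccccc2)O[C@H](c2ccc(OCc4ccccc4)cc2)[C@H](OCc2ccccc2)[C@@H]3OCc2ccccc2)c2ccc(OCc3ccccc3)c(OCc3ccccc3)c2OCC=C)cc1 | intermediate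
27 | (3R)-3-[3,4-bis(benzyloxy)-2-hydroxyphenyl]-1-(4-hydroxyphenyl)-3-Lw-propan-1-ol, both C1 epimers (precursor of the key step) | Oc1ccc(C(O)C[C@@H](c2cc3c(c(OCc4ccccc4)c2OCc2ccccc2)O[C@H](c2ccc(OCc4ccccc4)cc2)[C@H](OCc2ccccc2)[C@@H]3OCc2ccccc2)c2ccc(OCc3ccccc3)c(OCc3ccccc3)c2O)cc1 | intermediate
28 | 4-{(3R)-3-[3,4-bis(benzyloxy)-2-hydroxyphenyl]-3-Lw-propylidene}cyclohexa-2,5-dien-1-one (para-quinone methide) | O=C1C=CC(=CC[C@@H](c2cc3c(c(OCc4ccccc4)c2OCc2ccccc2)O[C@H](c2ccc(OCc4ccccc4)cc2)[C@H](OCc2ccccc2)[C@@H]3OCc2ccccc2)c2ccc(OCc3ccccc3)c(OCc3ccccc3)c2O)C=C1 | intermediate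
29 | (2S,4R)-7,8-bis(benzyloxy)-2-(4-hydroxyphenyl)-4-Lw-chroman, 2,4-trans (product of the key step) | Oc1ccc([C@@H]2C[C@@H](c3cc4c(c(OCc5ccccc5)c3OCc3ccccc3)O[C@H](c3ccc(OCc5ccccc5)cc3)[C@H](OCc3ccccc3)[C@@H]4OCc3ccccc3)c3ccc(OCc4ccccc4)c(OCc4ccccc4)c3O2)cc1 | intermediate
30 | CNP0209379.1, (2R,3R,4R)-6-[(2S,4S)-7,8-dihydroxy-2-(4-hydroxyphenyl)chroman-4-yl]-2-(4-hydroxyphenyl)chroman-3,4,7,8-tetrol | Oc1ccc([C@@H]2C[C@@H](c3cc4c(c(O)c3O)O[C@H](c3ccc(O)cc3)[C@H](O)[C@@H]4O)c3ccc(O)c(O)c3O2)cc1 | target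

Total step count: 18. Longest linear sequence: 14 steps (steps 1–10, then 15–18).

Steps most likely to fail

Step 17 (key step).
- What may go wrong: weak facial discrimination at the planar methide carbon.
- What may go wrong: acid-catalysed reopening of O1–C2, with drift toward the more relaxed ring.
- What may go wrong: tautomerisation of the alkyl-substituted methide to a styrene.
- The fallback sets out from 21 and 18 and returns at 30. It sets C2 by ketone reduction and SN2 closure instead of through a methide.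
- Aldehyde 21 is condensed (KOH, EtOH) with commercial 4'-benzyloxyacetophenone to give the ring B benzyl chalcone F1.
- Arylation of F1 with 18 under the conditions of step 15 gives the ring B benzyl ketone F2.
- Noyori transfer hydrogenation with RuCl(p-cymene)[(R,R)-TsDPEN] in HCO2H/Et3N gives the (1R)-carbinol F3.
- Pd(PPh3)4/NaBH4 removes the single allyl group and gives the C8a phenol F4.
- An intramolecular Mitsunobu reaction (PPh3, DIAD, toluene, 0 °C) closes O1–C2 with inversion and gives the octabenzyl flavan F5, in which ring B cannot form a neutral methide.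
- Hydrogenolysis as in step 18 gives 30.

Step 15.
- What may go wrong: slow insertion, because both aryl partners carry an ortho oxygen substituent.
- What may go wrong: protodeboronation of the electron-rich boronic acid outrunning addition.
- What may go wrong: incomplete facial control.
- The fallback sets out from 21 and 15 and returns at 25. It replaces catalysis by an auxiliary-controlled organocopper addition.
- Doebner–Knoevenagel condensation of 21 with malonic acid (pyridine, piperidine) gives the cinnamic acid F6.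
- Activation with pivaloyl chloride/Et3N and LiCl-mediated acylation of (R)-4-phenyl-1,3-oxazolidin-2-one gives the N-enoyl imide F7.
- Aryllithium 16 is made from 15 with n-BuLi at −78 °C without borate and is added together with MgBr2·OEt2 and CuBr·SMe2. The chelated s-cis imide is attacked on the face away from the 4-phenyl group, which gives the 3,3-diaryl imide F8.
- Me(MeO)NH·HCl/AlMe3 releases the auxiliary and gives the Weinreb amide F9.
- 4-(Allyloxy)phenylmagnesium bromide F10, made from 1-(allyloxy)-4-bromobenzene and Mg, converts F9 into 25.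

Step 8.
- What may go wrong: opening of the labile benzylic oxirane from the opposite face by carbonate or adventitious water, with loss of the cis relationship.
- What may go wrong: a hydride shift after ionisation at C4'.
- What may go wrong: sluggish uptake of CO2 at a hindered secondary centre.
- The fallback sets out from 11 and returns at 14. It sets C4' by ketone reduction instead of by displacement.
- Warming 11 with aqueous KOH in dioxane passes through epoxide 12, which hydroxide opens at C4' to give the 3',4'-trans diol F11.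
- MnO2 in CH2Cl2 oxidises only the benzylic C4' hydroxyl and gives the 2',3'-cis-3'-hydroxyflavanone F12.
- Luche reduction (NaBH4, CeCl3·7H2O, MeOH, −40 °C) delivers hydride as in step 5, from the face opposite ring B' and the 3'-hydroxyl, and gives 14.

Further compounds
F1 | step 17 | (E)-3-[2-(allyloxy)-3,4-bis(benzyloxy)phenyl]-1-[4-(benzyloxy)phenyl]prop-2-en-1-one | O=C(/C=C/c1ccc(OCc2ccccc2)c(OCc2ccccc2)c1OCC=C)c1ccc(OCc2ccccc2)cc1
F2 | step 17 | (3R)-3-[2-(allyloxy)-3,4-bis(benzyloxy)phenyl]-1-[4-(benzyloxy)phenyl]-3-Lw-propan-1-one | c1ccccc1COc1ccc(C(=O)C[C@@H](c2cc3c(c(OCc4ccccc4)c2OCc2ccccc2)O[C@H](c2ccc(OCc4ccccc4)cc2)[C@H](OCc2ccccc2)[C@@H]3OCc2ccccc2)c2ccc(OCc3ccccc3)c(OCc3ccccc3)c2OCC=C)cc1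
F3 | step 17 | (1R,3R)-3-[2-(allyloxy)-3,4-bis(benzyloxy)phenyl]-1-[4-(benzyloxy)phenyl]-3-Lw-propan-1-ol | c1ccccc1COc1ccc([C@H](O)C[C@@H](c2cc3c(c(OCc4ccccc4)c2OCc2ccccc2)O[C@H](c2ccc(OCc4ccccc4)cc2)[C@H](OCc2ccccc2)[C@@H]3OCc2ccccc2)c2ccc(OCc3ccccc3)c(OCc3ccccc3)c2OCC=C)cc1
F4 | step 17 | (1R,3R)-3-[3,4-bis(benzyloxy)-2-hydroxyphenyl]-1-[4-(benzyloxy)phenyl]-3-Lw-propan-1-ol | c1ccccc1COc1ccc([C@H](O)C[C@@H](c2cc3c(c(OCc4ccccc4)c2OCc2ccccc2)O[C@H](c2ccc(OCc4ccccc4)cc2)[C@H](OCc2ccccc2)[C@@H]3OCc2ccccc2)c2ccc(OCc3ccccc3)c(OCc3ccccc3)c2O)cc1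
F5 | step 17 | (2S,4R)-7,8-bis(benzyloxy)-2-[4-(benzyloxy)phenyl]-4-Lw-chroman, 2,4-trans | c1ccccc1COc1ccc([C@@H]2C[C@@H](c3cc4c(c(OCc5ccccc5)c3OCc3ccccc3)O[C@H](c3ccc(OCc5ccccc5)cc3)[C@H](OCc3ccccc3)[C@@H]4OCc3ccccc3)c3ccc(OCc4ccccc4)c(OCc4ccccc4)c3O2)cc1
F6 | step 15 | (E)-3-[2-(allyloxy)-3,4-bis(benzyloxy)phenyl]prop-2-enoic acid | OC(=O)/C=C/c1ccc(OCc2ccccc2)c(OCc2ccccc2)c1OCC=C
F7 | step 15 | (4R)-3-{(E)-3-[2-(allyloxy)-3,4-bis(benzyloxy)phenyl]prop-2-enoyl}-4-phenyl-1,3-oxazolidin-2-one | O=C(/C=C/c1ccc(OCc2ccccc2)c(OCc2ccccc2)c1OCC=C)N1[C@H](c2ccccc2)COC1=O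
F8 | step 15 | (4R)-3-{(3R)-3-[2-(allyloxy)-3,4-bis(benzyloxy)phenyl]-3-Lw-propanoyl}-4-phenyl-1,3-oxazolidin-2-one | O=C(C[C@@H](c1cc2c(c(OCc3ccccc3)c1OCc1ccccc1)O[C@H](c1ccc(OCc3ccccc3)cc1)[C@H](OCc1ccccc1)[C@@H]2OCc1ccccc1)c1ccc(OCc2ccccc2)c(OCc2ccccc2)c1OCC=C)N1[C@H](c2ccccc2)COC1=O
F9 | step 15 | (3R)-3-[2-(allyloxy)-3,4-bis(benzyloxy)phenyl]-N-methoxy-N-methyl-3-Lw-propanamide | CON(C)C(=O)C[C@@H](c1cc2c(c(OCc3ccccc3)c1OCc1ccccc1)O[C@H](c1ccc(OCc3ccccc3)cc1)[C@H](OCc1ccccc1)[C@@H]2OCc1ccccc1)c1ccc(OCc2ccccc2)c(OCc2ccccc2)c1OCC=C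
F10 | step 15 | 4-(allyloxy)phenylmagnesium bromide | C=CCOc1ccc([Mg]Br)cc1
F11 | step 8 | (2R,3R,4S)-7,8-bis(benzyloxy)-2-[4-(benzyloxy)phenyl]-6-bromochroman-3,4-diol, 2,3-cis-3,4-trans | Brc1cc2c(c(OCc3ccccc3)c1OCc1ccccc1)O[C@H](c1ccc(OCc3ccccc3)cc1)[C@H](O)[C@H]2O
F12 | step 8 | (2R,3S)-7,8-bis(benzyloxy)-2-[4-(benzyloxy)phenyl]-6-bromo-3-hydroxychroman-4-one, 2,3-cis | Brc1cc2c(c(OCc3ccccc3)c1OCc1ccccc1)O[C@H](c1ccc(OCc3ccccc3)cc1)[C@H](O)C2=O
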